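## Structural features

The target is a 2,2-dimethyl-2H-chromene: a benzene ring (ring A) fused through C4a and C8a to a pyran (ring B) that holds O1, the quaternary C2 with its two methyl groups, and the C3=C4 double bond. Ring A carries a 3-methylbut-2-enyl (prenyl) ether on C7 and, on C5, a two-carbon chain ending in a 4-hydroxyphenyl ring (ring C). The molecule is therefore a bibenzyl whose resorcinol half has one oxygen locked in the pyran and the other prenylated. There is no stereocentre and no stereogenic double bond (C3=C4 is cis by ring constraint), so the compound is achiral and no stereocentres stand next to each other. The fragile parts are the chromene (an acid-labile tertiary allylic aryl ether with a reducible styrene-type alkene), the prenyl aryl ether (acid-labile, ionisable by zerovalent palladium, reducible) and the free phenol; strong acid and hydrogenation are excluded late in the route. The real difficulty is regiochemical: ring A is 1,2,3,5-tetrasubstituted, its two meta oxygens must end up different, and the pyran must be fused on the side of O1 that faces the C5 chain, which direct chromenylation of a 5-alkylresorcinol does not control. The key step exploits the fact that C4a and C8a are neighbouring arene carbons and can be the two ends of an aryne, while O1, C4, C3 and C2 with its methyl groups are exactly the atoms of 3-methylbut-2-enal; a bromine on C5 directs that union and later becomes the C5–CH2 bond.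

## Logic of the disconnections

**18 to 14 and 15.** The aryl–alkyl bond C5–CH2 is cut, together with the O–acetyl bond of the ring-C phenol. This is the one carbon–carbon bond between ring A and the chain that can be formed without a later hydrogenation, which neither the C3=C4 alkene nor the prenyl alkene would survive. The cut leaves an aryl bromide and a commercial styrene whose phenol is already masked, so no separate protection or deprotection sequence is needed. The forward step must place boron on the terminal carbon of 15, leave no B–H to reach the alkenes of 14, couple faster than zerovalent palladium can ionise the allylic ether, and end with a base that removes only the acetate.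

**14 to 12 and 13.** The O7–CH2 bond is cut. The prenyl group is thereby introduced after every step that uses electrophilic bromine, an organolithium, a triflating agent, an aryne or a hot thiolate. The gain is a simple bromophenol. The demand is clean O-alkylation at the primary allylic carbon rather than C-alkylation or allylic transposition.

**12 to 11.** The O7–CH3 bond is cut. A methyl ether is the smallest placeholder that survives bromination, butyllithium, triflation and fluoride. Carrying the prenyl ether itself through those stages was weighed and set aside, because its electron-rich alkene would face electrophilic bromine and an aryne. The demand is a demethylation that is basic and nucleophilic, since acid opens the pyran, and that leaves the C5–Br bond alone.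

**11 to 6 and 7, through 8, 9 and 10.** Three bonds are cut: C8a–O1, C4a–C4 and O1–C2. Ring B disappears completely, and what remains is a benzene with bromine, methoxy and the silyl/triflate pair, plus a commercial enal. Atom mapping confirms the fit: the silyl-bearing carbon of 6 becomes C8a, the triflate-bearing carbon becomes C4a, its bromine-bearing neighbour becomes C5 and the methoxy-bearing carbon becomes C7. The demand is that the oxygen of 7 bonds to the aryne carbon remote from bromine and that 10 closes before anything else captures it.

**6 to 2, through 3, 4 and 5.** The C–Si and O–S bonds are cut. An ortho-silylaryl triflate comes from an ortho-bromophenol by O-silylation, bromine–lithium exchange, oxygen-to-carbon silyl shift and O-triflation. Because 2 has two equivalent ortho bromines, one is converted to silicon and the other is kept as the directing group and later handle, with no question of which reacts. The demand is a single exchange.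

**2 to 1.** The two C–Br bonds are cut. The free hydroxyl directs both brominations to its ortho positions and the methoxy group blocks the para position. The demand is dibromination without oxidation of the electron-rich ring to a quinone.

## Other disconnections considered

**Alternative 1:** The cut runs through ring A itself: C5–C6, C6–C7, C8–C8a and C4a–C8a are broken, leaving the acyclic diazo enone A2, which carries the future C5 chain and the future C4a prenyl group, and the siloxyalkyne A3.
- Forward key step: light would trigger Wolff rearrangement of A2 to a vinylketene, which adds A3 by [2+2] cycloaddition; the cyclobutenone opens (4π) to a dienylketene that closes (6π) and tautomerises to the phenol A1.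
- In its favour: every substituent of ring A is placed by the connectivity of A2 and A3, so nothing has to be steered. The two ring-A oxygens are also born different, free hydroxyl at C8a and silyl ether at C7.
- Against it here: A2 is a trisubstituted enone with a skipped diene and a diazo ketone, and needs a sequence of its own that is likely to be as long as the whole chosen route. The vinylketene carries a tethered prenyl alkene that could compete in an intramolecular [2+2] addition, and A3 is hydrolytically fragile.
- A1 still lacks ring B. Oxidative cyclisation of the ortho-prenylphenol with DDQ, exchange of silyl for prenyl at O7 and removal of the pivalate would follow, with DDQ facing two benzylic methylene groups.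
- Comparison: structurally the alternative builds ring A and leaves ring B for later, while the chosen plan buys ring A and builds ring B together with the C5 handle. Mechanistically both are cascades ending in a thermal electrocyclisation, one started by light and the other by fluoride at room temperature. In regiochemical certainty the alternative is the better, and in differentiating the two oxygens it is the equal. In step economy and operational simplicity (photochemistry, a diazo compound) it is clearly worse, estimated at about twice the length.

**Alternative 2:** The cut is the C3=C4 double bond of the pyran.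
- Forward key step: the diene A5, an ortho-vinylaryl 1,1-dimethylallyl ether, would be treated with second-generation Grubbs catalyst (H2IMes)(PCy3)Cl2Ru=CHPh to give the silyl-protected target A4 with loss of ethylene; Bu4NF would then give 18.
- In its favour: chromene-forming ring-closing metathesis is neutral and tolerant, the gem-dimethyl group helps closure, and the ring closure has no regiochemical ambiguity. A4 is one mild deprotection from the target, so the end-game is gentler than in the chosen plan (no hot thiolate, no palladium beside a prenyl ether); on this point the alternative is the better.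
- Against it here: the whole difficulty moves into A5. Ring A must already carry the vinyl group between the chain and the tertiary ether, plus the prenyl ether.
- The tertiary allylic aryl ether cannot be made by simple alkylation and needs a propargylation and semihydrogenation detour. The propargyl-ether stage of that detour could be closed to the chromene thermally, which would make the metathesis redundant.
- The 1,1-dimethylallyl ether of A5 is prone to ionisation and to aromatic Claisen rearrangement toward the free C8 position. The ruthenium carbene could also engage the prenyl alkene or isomerise the allylic ethers.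
- Comparison: structurally the metathesis makes one C=C bond and sets none of the ring-A pattern, whereas the aryne step makes three bonds and sets that pattern. Mechanistically it is a metal-carbene [2+2] and cycloreversion against a metal-free polar [2+2] and electrocyclisation. The alternative is the equal in predictability of the ring closure. In step economy it is worse, since A5 alone is estimated at eight to ten steps.

**Alternative 3:** The cut is C4a–C5 within ring A.
- Forward key step: the triketo ester A7 would be treated with base; the C2 enolate adds to the C7 ketone, and dehydration and enolisation give the resorcylate A6.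
- In its favour: it mirrors the polyketide origin of bibenzyls, and every ring-A position is fixed by the chain. The ester on C4a hydrogen-bonds the C8a hydroxyl, so the C7 hydroxyl of A6 could be prenylated selectively with no placeholder; here the alternative is better than the chosen plan, which needs a methyl ether and its removal.
- Against it here: A7 has to be assembled by polyanion acylation and is open to competing cyclisations (Claisen-type closure onto the ester, pyranone formation).
- A6 has no ring B. The ester carbon must be reduced to the aldehyde level, extended by a 2-methylpropenyl nucleophile and cyclised through an ortho-quinone methide, and the silyl ether removed. That is four or five further steps, some of which would need phenol protection.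
- Comparison: structurally the alternative forms one ring-A bond and the chosen plan forms the heterocycle. Mechanistically it is an ionic aldol condensation under equilibrium control against a kinetically controlled aryne capture. It is the equal in regiochemical certainty and the better in oxygen differentiation. In step economy it is worse, estimated at ten or more steps against six.

Key step: step 3

Remark on the chemistry: the target has no stereocentre, so none has to be set. Silyl ether 3 is carried on crude in the same flask after evaporation of volatiles and is counted as an intermediate of step 2. The geometry written for 10 is the one that can cyclise.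

## Route

Step 1
Reactants: 1 4-methoxyphenol
Product: 2 2,6-dibromo-4-methoxyphenol
Conditions: NBS (2.05 equiv), i-Pr2NH (10 mol %), CH2Cl2, 0 °C to rt
Reagents that add atoms: N-bromosuccinimide, O=C1CCC(=O)N1Br
Why: Electrophilic aromatic bromination: the free hydroxyl outranks the methoxy group as director and the amine-derived N-bromoamine delivers bromine ortho to the hydroxyl through hydrogen bonding, so both flanking positions are brominated while the para position is blocked.

Step 2
Reactants: 2 2,6-dibromo-4-methoxyphenol
Product: 6 2-bromo-4-methoxy-6-(trimethylsilyl)phenyl trifluoromethanesulfonate, via silyl ether 3 (not isolated), via aryllithium 4 (not isolated), via lithium phenoxide 5 (not isolated)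
Conditions: HMDS, THF, 70 °C, then evaporation; n-BuLi (1.05 equiv), THF, −100 to −80 °C; Tf2O, −100 to −80 °C; aq NaHCO3
Reagents that add atoms: hexamethyldisilazane, C[Si](C)(C)N[Si](C)(C)C; trifluoromethanesulfonic anhydride, O=S(=O)(OS(=O)(=O)C(F)(F)F)C(F)(F)F
Why: O-Silylation masks the phenol; bromine–lithium exchange at one of the two equivalent bromines gives 4, whose carbanion takes the silyl group from oxygen in a 1,3 retro-Brook shift to phenoxide 5, which Tf2O traps at oxygen. This is the standard one-flask preparation of ortho-silylaryl triflates, and the symmetry of 3 removes any question of which bromine reacts.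

Step 3
Reactants: 6 2-bromo-4-methoxy-6-(trimethylsilyl)phenyl trifluoromethanesulfonate; 7 3-methylbut-2-enal
Product: 11 5-bromo-7-methoxy-2,2-dimethyl-2H-chromene, via aryne 8 (not isolated), via benzoxete 9 (not isolated), via quinone methide 10 (not isolated)
Conditions: CsF (3 equiv), 7 (5 equiv), MeCN, 25 °C, 6 added over 4 h
Reagents that add atoms: none
Why: Fluoride attacks silicon of 6 and the resulting aryl anion expels triflate to give aryne 8. The σ-withdrawing bromine distorts 8 so that the aryne carbon remote from it is the more linear and electrophilic one; the carbonyl oxygen of 7 attacks there, the carbanion developing next to bromine closes onto the carbonyl carbon, and this stepwise formal [2+2] addition forms C8a–O1 and C4a–C4 in benzoxete 9. The strained four-membered ring of 9 opens by 4π electrocyclic cleavage of its C–O bond to the ortho-quinone methide 10, in which the peri bromine pushes the 2-methylpropenyl arm to the oxygen side. A thermal disrotatory oxa-6π electrocyclisation then joins O1 to C2 and restores the aromatic ring, which is the mode by which the six-membered pyran is closed. The closest known reaction type is the insertion of arynes into the C=O bond of α,β-unsaturated aldehydes and of formamides, which leads to 2H-chromenes and salicylaldehydes through the same benzoxete and quinone methide sequence. No stereocentre is created in 11 because C2 carries two methyl groups, and the stereocentre of transient 9 is racemic and is erased on ring opening. The selectivity needed is regiochemical, oxygen on the carbon remote from bromine, and it is secured by the inductive bias of the 3-bromoaryne, against which the methoxy group, para to the carbanionic carbon, exerts only a weak opposing pull. Carbonyl addition is favoured over a [4+2] addition across the enal by the two β-methyl groups, and capture of 10 by a second aryne is held back by adding 6 slowly to an excess of 7.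

Step 4
Reactants: 11 5-bromo-7-methoxy-2,2-dimethyl-2H-chromene
Product: 12 5-bromo-2,2-dimethyl-2H-chromen-7-ol
Conditions: NaSEt (4 equiv), DMF, 120 °C; then AcOH/H2O, 0 °C
Reagents that add atoms: none
Why: Thiolate O-demethylation by SN2 attack of ethanethiolate at the methyl carbon; the tertiary allylic C2–O1 bond cannot be attacked in this way, the unactivated electron-rich aryl bromide offers no easy substitution path, and the basic medium spares the acid-sensitive chromene.

Step 5
Reactants: 12 5-bromo-2,2-dimethyl-2H-chromen-7-ol; 13 1-bromo-3-methylbut-2-ene (prenyl bromide)
Product: 14 5-bromo-2,2-dimethyl-7-(3-methylbut-2-enyloxy)-2H-chromene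
Conditions: K2CO3 (2 equiv), acetone, 50 °C
Reagents that add atoms: none
Why: Williamson ether synthesis: the phenoxide formed with K2CO3 in a polar aprotic solvent is alkylated at oxygen by the primary allylic bromide in an SN2 reaction, which is favoured over C-alkylation and over attack at the tertiary allylic terminus.

Step 6
Reactants: 14 5-bromo-2,2-dimethyl-7-(3-methylbut-2-enyloxy)-2H-chromene; 15 4-ethenylphenyl acetate (4-acetoxystyrene)
Product: 18 4-{2-[2,2-dimethyl-7-(3-methylbut-2-enyloxy)-2H-chromen-5-yl]ethyl}phenol (target), via alkylborane 16 (not isolated), via aryl acetate 17 (not isolated)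
Conditions: 15 (1.45 equiv), 9-BBN (1.4 equiv), THF, 0 °C to rt; then 14, PdCl2(dppf) (5 mol %), K3PO4 (3 M aq, 3 equiv), DMF, 60 °C; then NaOH, MeOH/H2O, rt; AcOH to pH 6
Reagents that add atoms: none
Why: Anti-Markovnikov hydroboration of the styrene with 9-BBN gives the primary alkylborane 16, which undergoes B-alkyl Suzuki–Miyaura coupling with the aryl bromide (oxidative addition, base-assisted transmetalation, reductive elimination, the wide bite angle of dppf favouring reductive elimination over β-hydride elimination). Hydroxide in methanol then saponifies the aryl acetate; any part already cleaved under the phosphate is the same product.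

## Compound list

1 | 4-methoxyphenol | COc1ccc(O)cc1 | starting material
2 | 2,6-dibromo-4-methoxyphenol | COc1cc(Br)c(O)c(Br)c1 | intermediate
3 | (2,6-dibromo-4-methoxyphenoxy)trimethylsilane | COc1cc(Br)c(O[Si](C)(C)C)c(Br)c1 | intermediate
4 | [3-bromo-5-methoxy-2-(trimethylsilyloxy)phenyl]lithium | [Li]c1cc(OC)cc(Br)c1O[Si](C)(C)C | intermediate
5 | lithium 2-bromo-4-methoxy-6-(trimethylsilyl)phenolate | [Li+].[O-]c1c(Br)cc(OC)cc1[Si](C)(C)C | intermediate
6 | 2-bromo-4-methoxy-6-(trimethylsilyl)phenyl trifluoromethanesulfonate | COc1cc(Br)c(OS(=O)(=O)C(F)(F)F)c([Si](C)(C)C)c1 | intermediate
7 | 3-methylbut-2-enal | CC(C)=CC=O | starting material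
8 | 3-bromo-5-methoxybenzyne (3-bromo-5-methoxy-1,2-didehydrobenzene) | COC1=CC#CC(Br)=C1 | intermediate
9 | 3-bromo-5-methoxy-2-(2-methylprop-1-enyl)-2H-benzo[b]oxete (racemic) | COc1cc(Br)c2C(C=C(C)C)Oc2c1 | intermediate
10 | (6E)-5-bromo-3-methoxy-6-(3-methylbut-2-enylidene)cyclohexa-2,4-dien-1-one | COC1=CC(=O)/C(=C\C=C(C)C)C(Br)=C1 | intermediate
11 | 5-bromo-7-methoxy-2,2-dimethyl-2H-chromene | COc1cc(Br)c2C=CC(C)(C)Oc2c1 | intermediate
12 | 5-bromo-2,2-dimethyl-2H-chromen-7-ol | Oc1cc(Br)c2C=CC(C)(C)Oc2c1 | intermediate
13 | 1-bromo-3-methylbut-2-ene (prenyl bromide) | CC(C)=CCBr | starting material
14 | 5-bromo-2,2-dimethyl-7-(3-methylbut-2-enyloxy)-2H-chromene | CC(C)=CCOc1cc(Br)c2C=CC(C)(C)Oc2c1 | intermediate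
15 | 4-ethenylphenyl acetate (4-acetoxystyrene) | CC(=O)Oc1ccc(C=C)cc1 | starting material
16 | 4-[2-(9-borabicyclo[3.3.1]nonan-9-yl)ethyl]phenyl acetate | CC(=O)Oc1ccc(CCB2C3CCCC2CCC3)cc1 | intermediate
17 | 4-{2-[2,2-dimethyl-7-(3-methylbut-2-enyloxy)-2H-chromen-5-yl]ethyl}phenyl acetate | CC(C)=CCOc1cc(CCc2ccc(OC(C)=O)cc2)c2c(c1)OC(C)(C)C=C2 | intermediate
18 | 4-{2-[2,2-dimethyl-7-(3-methylbut-2-enyloxy)-2H-chromen-5-yl]ethyl}phenol | CC(C)=CCOc1cc(CCc2ccc(O)cc2)c2c(c1)OC(C)(C)C=C2 | target

## Step count and least certain steps

Total step count: 6. Longest linear sequence: 6 steps (1, 2, 6, 11, 12, 14, 18); 7, 13 and 15 are commercial and enter directly.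

**Step 3 (key step).** The most likely failure is interception of quinone methide 10 by a second molecule of aryne 8 before the electrocyclisation, together with fluoride-induced self-condensation of the enolisable aldehyde 7; both consume material. A smaller risk is erosion of the regiochemical bias of bromine by the methoxy group.
The fallback separates the aryne capture from the enal. It sets out from 6, which would be treated with CsF in DMF as solvent and reactant. The aryne inserts into the formamide C=O bond in the same sense, and aqueous work-up should give 2-bromo-6-hydroxy-4-methoxybenzaldehyde F1. Addition of Me2C=CHMgBr (2.2 equiv, THF, 0 °C) should give 3-bromo-2-(1-hydroxy-3-methylbut-2-enyl)-5-methoxyphenol F2. Gentle heating of F2 in toluene should expel water to give the same quinone methide 10, which closes as before. The fallback comes back to the route at 11.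

**Step 2.** The most likely failure is attack of butyllithium at silicon, or a second bromine–lithium exchange competing with the first. O-Triflation of phenoxide 5 may also be slow, since its oxygen is flanked by bromine and trimethylsilyl, and that leaves time for side reactions of Tf2O.
The fallback forms the C–Si bond with an external electrophile instead of the oxygen-to-carbon shift. It sets out from 2, which would be treated with n-BuLi (2.1 equiv); the first equivalent makes the phenoxide, whose charge disfavours exchange of the second bromine. Me3SiCl (2.5 equiv) should then give [2-bromo-4-methoxy-6-(trimethylsilyl)phenoxy]trimethylsilane F3. Mild methanolysis (K2CO3, MeOH) should free 2-bromo-4-methoxy-6-(trimethylsilyl)phenol F4, which would be triflated separately (Tf2O, pyridine, CH2Cl2, 0 °C). The fallback comes back to the route at 6.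

**Step 4.** The most likely failure is displacement or reductive loss of the bromine by the thiolate at 120 °C in competition with demethylation, and stalling of the reaction before completion.
The fallback moves the coupling ahead of the demethylation, so that the thiolate meets no aryl bromide. It sets out from 11 and alkylborane 16 (made from 15 as in step 6):
- Coupling with PdCl2(dppf) and aqueous NaOH, which also removes the acetate, should give 4-[2-(7-methoxy-2,2-dimethyl-2H-chromen-5-yl)ethyl]phenol F5.
- Dihydropyran with pyridinium tosylate should give the base-stable acetal 2-{4-[2-(7-methoxy-2,2-dimethyl-2H-chromen-5-yl)ethyl]phenoxy}oxane F6.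
- NaSEt in DMF should then give 2,2-dimethyl-5-{2-[4-(oxan-2-yloxy)phenyl]ethyl}-2H-chromen-7-ol F7.
- Alkylation with 13 and K2CO3 should give 2-(4-{2-[2,2-dimethyl-7-(3-methylbut-2-enyloxy)-2H-chromen-5-yl]ethyl}phenoxy)oxane F8.
- Pyridinium tosylate in methanol should remove the acetal.

The fallback comes back to the route at 18.

**Step 6.** The most likely failure is slow oxidative addition into the electron-rich C5–Br bond beside the ring fusion. That leaves time for protodeboronation or β-hydride elimination of the alkylborane, and for zerovalent palladium to ionise the prenyl aryl ether with loss of the prenyl group. Residual B–H could also add to the chromene alkene.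
The fallback couples before prenylation, so the coupling can be forced with no palladium-labile group present. It sets out from 12 and 15:
- Methanolysis of 15 (K2CO3, MeOH) should give 4-ethenylphenol F9, which would be silylated at once (i-Pr3SiCl, imidazole) to (4-ethenylphenoxy)triisopropylsilane F10.
- Hydroboration with 9-BBN should give 9-{2-[4-(triisopropylsilyloxy)phenyl]ethyl}-9-borabicyclo[3.3.1]nonane F11.
- Coupling of F11 with 12 (PdCl2(dppf), K3PO4) should give 2,2-dimethyl-5-{2-[4-(triisopropylsilyloxy)phenyl]ethyl}-2H-chromen-7-ol F12.
- Alkylation with 13 and K2CO3 should give triisopropyl(4-{2-[2,2-dimethyl-7-(3-methylbut-2-enyloxy)-2H-chromen-5-yl]ethyl}phenoxy)silane F13.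
- Bu4NF should remove the silyl group.

The fallback comes back to the route at 18.

## Further compounds

F1 | step 3 | 2-bromo-6-hydroxy-4-methoxybenzaldehyde | COc1cc(O)c(C=O)c(Br)c1
F2 | step 3 | 3-bromo-2-(1-hydroxy-3-methylbut-2-enyl)-5-methoxyphenol (racemic) | COc1cc(O)c(C(O)C=C(C)C)c(Br)c1
F3 | step 2 | [2-bromo-4-methoxy-6-(trimethylsilyl)phenoxy]trimethylsilane | COc1cc(Br)c(O[Si](C)(C)C)c([Si](C)(C)C)c1
F4 | step 2 | 2-bromo-4-methoxy-6-(trimethylsilyl)phenol | COc1cc(Br)c(O)c([Si](C)(C)C)c1
F5 | step 4 | 4-[2-(7-methoxy-2,2-dimethyl-2H-chromen-5-yl)ethyl]phenol | COc1cc(CCc2ccc(O)cc2)c2C=CC(C)(C)Oc2c1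
F6 | step 4 | 2-{4-[2-(7-methoxy-2,2-dimethyl-2H-chromen-5-yl)ethyl]phenoxy}oxane (racemic) | COc1cc(CCc2ccc(OC3CCCCO3)cc2)c2C=CC(C)(C)Oc2c1
F7 | step 4 | 2,2-dimethyl-5-{2-[4-(oxan-2-yloxy)phenyl]ethyl}-2H-chromen-7-ol (racemic) | Oc1cc(CCc2ccc(OC3CCCCO3)cc2)c2C=CC(C)(C)Oc2c1
F8 | step 4 | 2-(4-{2-[2,2-dimethyl-7-(3-methylbut-2-enyloxy)-2H-chromen-5-yl]ethyl}phenoxy)oxane (racemic) | CC(C)=CCOc1cc(CCc2ccc(OC3CCCCO3)cc2)c2C=CC(C)(C)Oc2c1
F9 | step 6 | 4-ethenylphenol | C=Cc1ccc(O)cc1
F10 | step 6 | (4-ethenylphenoxy)triisopropylsilane | C=Cc1ccc(O[Si](C(C)C)(C(C)C)C(C)C)cc1
F11 | step 6 | 9-{2-[4-(triisopropylsilyloxy)phenyl]ethyl}-9-borabicyclo[3.3.1]nonane | CC(C)[Si](Oc1ccc(CCB2C3CCCC2CCC3)cc1)(C(C)C)C(C)C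
F12 | step 6 | 2,2-dimethyl-5-{2-[4-(triisopropylsilyloxy)phenyl]ethyl}-2H-chromen-7-ol | Oc1cc(CCc2ccc(O[Si](C(C)C)(C(C)C)C(C)C)cc2)c2C=CC(C)(C)Oc2c1
F13 | step 6 | triisopropyl(4-{2-[2,2-dimethyl-7-(3-methylbut-2-enyloxy)-2H-chromen-5-yl]ethyl}phenoxy)silane | CC(C)=CCOc1cc(CCc2ccc(O[Si](C(C)C)(C(C)C)C(C)C)cc2)c2C=CC(C)(C)Oc2c1
A1 | alternative 1 | 4-{2-[3-hydroxy-2-(3-methylbut-2-enyl)-5-(triisopropylsilyloxy)phenyl]ethyl}phenyl 2,2-dimethylpropanoate | CC(C)=CCc1c(O)cc(O[Si](C(C)C)(C(C)C)C(C)C)cc1CCc1ccc(OC(=O)C(C)(C)C)cc1
A2 | alternative 1 | 4-[(3E)-3-(diazoacetyl)-7-methylocta-3,6-dienyl]phenyl 2,2-dimethylpropanoate | [N-]=[N+]=CC(=O)/C(CCc1ccc(OC(=O)C(C)(C)C)cc1)=C/CC=C(C)C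
A3 | alternative 1 | (ethynyloxy)triisopropylsilane | C#CO[Si](C(C)C)(C(C)C)C(C)C
A4 | alternative 2 | tert-butyl(4-{2-[2,2-dimethyl-7-(3-methylbut-2-enyloxy)-2H-chromen-5-yl]ethyl}phenoxy)dimethylsilane | CC(C)=CCOc1cc(CCc2ccc(O[Si](C)(C)C(C)(C)C)cc2)c2c(c1)OC(C)(C)C=C2
A5 | alternative 2 | tert-butyl(4-{2-[2-ethenyl-3-(2-methylbut-3-en-2-yloxy)-5-(3-methylbut-2-enyloxy)phenyl]ethyl}phenoxy)dimethylsilane | C=Cc1c(CCc2ccc(O[Si](C)(C)C(C)(C)C)cc2)cc(OCC=C(C)C)cc1OC(C)(C)C=C
A6 | alternative 3 | methyl 2,4-dihydroxy-6-{2-[4-(triisopropylsilyloxy)phenyl]ethyl}benzoate | COC(=O)c1c(O)cc(O)cc1CCc1ccc(O[Si](C(C)C)(C(C)C)C(C)C)cc1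
A7 | alternative 3 | methyl 3,5,7-trioxo-9-[4-(triisopropylsilyloxy)phenyl]nonanoate | COC(=O)CC(=O)CC(=O)CC(=O)CCc1ccc(O[Si](C(C)C)(C(C)C)C(C)C)cc1
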